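**Retrosynthetic overview**
1. Feature: in ring A the gem-dimethyl carbon C4 lies between the C3 ketone and the ring-fusion methine C5, and H5 is cis to the C10 methyl group. C4 is read as the α-carbon of an isopropyl ketone tethered to C10 and C5 as the β-carbon of a ring B enone (C5=C6–C7=O), so C4–C5 is an intramolecular Michael bond whose natural outcome is the cis fusion.
2. Endgame: C12–C13 is made by B-alkyl Suzuki–Miyaura coupling of a C9 vinyl group with a C13 (E)-alkenyl iodide from geranyl bromide. The auxiliary C7 oxygen is removed by 8-OH-directed reduction and Barton–McCombie deoxygenation, which leave the C3 ketone untouched.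
3. C8 (8β-CH3, 8α-OH) is completed on monocyclic ring B by methylation and then Rubottom oxidation, both anti to the C9 vinyl group, with C3 masked as a dioxolane. After ring closure the C2–H bonds would compete for base and ring A would cover the α face. A blocked C8 also leaves the isopropyl ketone as the only enolisable carbonyl in the key step.
4. C9 and C10 come from one catalytic event: a copper-catalysed enantioselective vinyl addition that desymmetrises a prochiral 4,4-disubstituted cyclohexadienone built from propanal, isopropyl vinyl ketone and methyl vinyl ketone.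
5. Ring order: ring B (step 2, Robinson-type annulation), then ring A (step 9, Michael closure).

Key step: step 9

Numbering: terpenoid numbering is used for ring atoms (ring A = C1–C5, C10; ring B = C5–C10; vinyl = C11, C12), and β is the face of the C10 methyl group.
Assumption: the (R,S,S)-phosphoramidite–copper catalyst is taken to select the enone face in the sense known for simple cyclohex-2-enones; if a trial run shows the opposite sense, the enantiomeric ligand is used and nothing else changes.

**Step 1**
Reactants: 1 propanal; 2 4-methylpent-1-en-3-one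
Product: 3 2,6-dimethyl-5-oxoheptanal
Conditions: (S)-2-[methoxy(diphenyl)methyl]pyrrolidine (5 mol%), ethyl 3,4-dihydroxybenzoate (20 mol%), neat, 4 °C
Reagents that add atoms: none
Why: Enamine-catalysed Michael addition, in which the amine turns propanal into an enamine that adds to the unhindered terminus of the vinyl ketone, the α-branched product is too hindered to add a second time, and the configuration of the new α-methyl centre is irrelevant because this carbon becomes the prochiral C10.

**Step 2**
Reactants: 3 2,6-dimethyl-5-oxoheptanal; 4 but-3-en-2-one (methyl vinyl ketone)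
Product: 7 4-methyl-4-(4-methyl-3-oxopentyl)cyclohex-2-en-1-one (racemic), via pyrrolidine enamine 5 (not isolated), via diketo aldehyde 6 (not isolated)
Conditions: pyrrolidine, toluene, reflux (−H2O); 4, 0 °C → rt; then 6 M aq. HCl, rt
Reagents that add atoms: none
Why: Stork enamine Michael addition followed by acid-promoted aldol condensation (Robinson-type annulation of an α-branched aldehyde), in which pyrrolidine condenses only with the aldehyde, the trisubstituted enamine creates the quaternary C10 on addition to 4, and of the possible aldol closures only attack of the methyl ketone CH3 on the aldehyde can dehydrate, so ring B should form as the 4,4-disubstituted cyclohexenone.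

**Step 3**
Reactants: 7 4-methyl-4-(4-methyl-3-oxopentyl)cyclohex-2-en-1-one
Product: 8 4-methyl-4-{2-[2-(propan-2-yl)-1,3-dioxolan-2-yl]ethyl}cyclohex-2-en-1-one (racemic)
Conditions: HOCH2CH2OH, p-TsOH·H2O (cat.), benzene, reflux (−H2O)
Reagents that add atoms: ethylene glycol, OCCO
Why: Chemoselective acid-catalysed ketalisation, because the saturated ketone is more electrophilic than the conjugated one, which also cannot deconjugate since C10 bears no hydrogen, a selectivity well established for enediones whose saturated ketone is likewise hindered.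

**Step 4**
Reactants: 8 4-methyl-4-{2-[2-(propan-2-yl)-1,3-dioxolan-2-yl]ethyl}cyclohex-2-en-1-one
Product: 10 4-methyl-4-{2-[2-(propan-2-yl)-1,3-dioxolan-2-yl]ethyl}cyclohexa-2,5-dien-1-one (prochiral), via trimethylsilyl dienol ether 9 (not isolated)
Conditions: LiN(iPr)2, Me3SiCl, THF, −78 °C; then Pd(OAc)2 (1.05 equiv), MeCN, rt
Reagents that add atoms: none
Why: Saegusa–Ito oxidation, in which the α' methylene is the only acidic site once C3 is masked, so a single cross-conjugated silyl dienol ether forms and divalent palladium converts it by β-hydride elimination into the symmetric dienone, erasing the C10 stereocentre.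

**Step 5**
Reactants: 10 4-methyl-4-{2-[2-(propan-2-yl)-1,3-dioxolan-2-yl]ethyl}cyclohexa-2,5-dien-1-one
Product: 11 (4S,5R)-5-ethenyl-4-methyl-4-{2-[2-(propan-2-yl)-1,3-dioxolan-2-yl]ethyl}cyclohex-2-en-1-one (vinyl cis to the ring methyl group)
Conditions: CH2=CHMgBr + Me2AlCl (Et2O, 0 °C) → CH2=CHAlMe2; copper thiophene-2-carboxylate Cu(O2CC4H3S) (5 mol%), (R,S,S)-phosphoramidite from (R)-BINOL and bis[(S)-1-phenylethyl]amine (10 mol%), Et2O, −30 °C; aq. NH4Cl
Reagents that add atoms: dimethyl(vinyl)aluminium, C=C[Al](C)C (made in the flask from vinylmagnesium bromide, C=C[Mg]Br, and Me2AlCl)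
Why: Copper-catalysed asymmetric conjugate addition of an alkenylalane, a reaction type established for cyclic enones and, with alkylzinc and alkylaluminium reagents, for the desymmetrisation of 4,4-disubstituted cyclohexadienones, in which the chiral copper complex selects the prochiral enone face and so sets C9, while delivery on the ring face bearing the small C10 methyl group rather than the ketal chain decides which enantiotopic alkene reacts and so sets C10.

**Step 6**
Reactants: 11 (4S,5R)-5-ethenyl-4-methyl-4-{2-[2-(propan-2-yl)-1,3-dioxolan-2-yl]ethyl}cyclohex-2-en-1-one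
Product: 12 (4S,5S,6S)-5-ethenyl-4,6-dimethyl-4-{2-[2-(propan-2-yl)-1,3-dioxolan-2-yl]ethyl}cyclohex-2-en-1-one (8α-methyl, trans to vinyl)
Conditions: LiN(iPr)2, THF, −78 °C; MeI, −78 → −20 °C
Reagents that add atoms: iodomethane, CI
Why: Kinetic α'-alkylation of an enone, in which the base can only remove a C8 proton and iodomethane approaches the cross-conjugated dienolate anti to the neighbouring C9 vinyl group, a provisional C8 configuration that is erased in the next step.

**Step 7**
Reactants: 12 (4S,5S,6S)-5-ethenyl-4,6-dimethyl-4-{2-[2-(propan-2-yl)-1,3-dioxolan-2-yl]ethyl}cyclohex-2-en-1-one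
Product: 14 (4S,5R,6S)-5-ethenyl-4,6-dimethyl-4-{2-[2-(propan-2-yl)-1,3-dioxolan-2-yl]ethyl}-6-(triethylsilyloxy)cyclohex-2-en-1-one (8α-OSiEt3, 8β-methyl), via triethylsilyl dienol ether 13 (not isolated)
Conditions: KN(SiMe3)2, THF, −78 °C; Et3SiCl; then m-CPBA, NaHCO3, CH2Cl2, −20 → 0 °C
Reagents that add atoms: chlorotriethylsilane, CC[Si](Cl)(CC)CC; m-chloroperoxybenzoic acid, OOC(=O)c1cccc(Cl)c1
Why: Rubottom oxidation of a 2-silyloxydiene, in which C8–H is the only acidic hydrogen, the peracid attacks the electron-rich tetrasubstituted C7=C8 enol ether rather than the vinyl or C5=C6 alkene and does so from the α face, anti to the adjacent C9 vinyl group and remote from the C10 methyl group, and migration of silicon in the opened silyloxy epoxide leaves the new 8α-oxygen already protected.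

**Step 8**
Reactants: 14 (4S,5R,6S)-5-ethenyl-4,6-dimethyl-4-{2-[2-(propan-2-yl)-1,3-dioxolan-2-yl]ethyl}-6-(triethylsilyloxy)cyclohex-2-en-1-one
Product: 15 (4S,5R,6S)-5-ethenyl-4,6-dimethyl-4-(4-methyl-3-oxopentyl)-6-(triethylsilyloxy)cyclohex-2-en-1-one
Conditions: PPTS (cat.), acetone/H2O, 50 °C
Reagents that add atoms: water, O
Why: Mild acid-catalysed ketal hydrolysis, since the crowded ketal of a branched ketone is cleaved by a pyridinium acid in wet acetone under conditions that a tertiary, doubly flanked triethylsilyl ether should tolerate.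

**Step 9**
Reactants: 15 (4S,5R,6S)-5-ethenyl-4,6-dimethyl-4-(4-methyl-3-oxopentyl)-6-(triethylsilyloxy)cyclohex-2-en-1-one
Product: 16 cis-fused (5S,8S,9R,10S)-4,4,8,10-tetramethyl-8α-(triethylsilyloxy)-9β-vinyldecalin-3,7-dione (5β-H, 10β-methyl)
Conditions: KOtBu (0.3 equiv), tBuOH/THF, 0 °C → rt; aq. NH4Cl
Reagents that add atoms: none
Why: tert-Butoxide reversibly deprotonates C2 and C4 of the isopropyl ketone, the only enolisable carbonyl now that C8 is fully substituted; the tetrasubstituted C4 enolate adds to C5 of the C5=C6–C7=O enone, and tBuOH protonates the resulting C6=C7 enolate and regenerates the base. The closest known reaction type is the base-mediated intramolecular Michael addition of a ketone enolate to a 4,4-disubstituted cyclohexenone, a known entry to cis-fused decalindiones, with quaternary-carbon formation from an isopropyl ketone at the demanding end of its scope. Ring A closes in a 6-(enolendo)-exo-trig mode through a chair-like six-membered transition state, delivering the C3 ketone and the gem-dimethyl carbon together. The new stereocentre C5 is controlled by C10: the three-atom tether stands on the α face of ring B and can overlap only with the α lobe of the enone π* orbital at the adjacent C5, so C4 bonds α and H5 ends β, cis to the C10 methyl group as in the target, whereas a trans closure would require in-plane attack without orbital overlap. The selectivity needed is attack by C4 rather than C2, and it is secured because C2 could only form a four-membered ring at C5 or a reversible bridged aldol at C7, so the equilibrating enolates drain through the single productive channel. C8, C9 and C10 carry no acidic hydrogen and cannot epimerise under these conditions.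

**Step 10**
Reactants: 16 cis-fused 4,4,8,10-tetramethyl-8α-(triethylsilyloxy)-9β-vinyldecalin-3,7-dione
Product: 17 cis-fused (5S,8S,9R,10S)-8α-hydroxy-4,4,8,10-tetramethyl-9β-vinyldecalin-3,7-dione
Conditions: HF·pyridine, THF, 0 °C → rt
Reagents that add atoms: none
Why: Fluoride-driven desilylation, powered by the strong Si–F bond and run in a buffered, non-basic medium so that the liberated tertiary α-ketol has no opportunity to rearrange.

**Step 11**
Reactants: 17 cis-fused 8α-hydroxy-4,4,8,10-tetramethyl-9β-vinyldecalin-3,7-dione
Product: 18 cis-fused (5S,7S,8S,9R,10S)-7β,8α-dihydroxy-4,4,8,10-tetramethyl-9β-vinyldecalin-3-one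
Conditions: Me4NBH(OAc)3, MeCN/AcOH, −20 °C → rt
Reagents that add atoms: none
Why: Hydroxyl-directed triacetoxyborohydride reduction, in which the reagent is too weak to reduce an isolated ketone, so only the C7 carbonyl receives hydride, delivered internally from the α face after the 8α-hydroxyl has displaced an acetate on boron (7β-alcohol expected, a centre removed in step 13), and the C3 ketone is retained.

**Step 12**
Reactants: 18 cis-fused 7β,8α-dihydroxy-4,4,8,10-tetramethyl-9β-vinyldecalin-3-one
Product: 19 7β-O-(phenoxythiocarbonyl) derivative of 18 (8α-OH free)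
Conditions: PhOC(S)Cl, pyridine, CH2Cl2, 0 °C
Reagents that add atoms: O-phenyl chlorothionoformate, ClC(=S)Oc1ccccc1
Why: Selective thioacylation of a secondary alcohol beside a tertiary one, since the crowded 8α-hydroxyl is not acylated under these conditions and the low temperature with pyridine as the only base disfavours its later closure onto the thiocarbonyl group.

**Step 13**
Reactants: 19 7β-O-(phenoxythiocarbonyl) derivative of 18
Product: 20 cis-fused (5S,8R,9R,10S)-8α-hydroxy-4,4,8,10-tetramethyl-9β-vinyldecalin-3-one
Conditions: Bu3SnH, AIBN (cat.), toluene, 90 °C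
Reagents that add atoms: none
Why: Barton–McCombie deoxygenation, in which the stannyl radical adds to sulfur, β-scission releases the secondary C7 radical, and this abstracts hydrogen from the stannane faster than it can engage the C9 vinyl group (only three- or four-membered closures are open to it), while hydroxyl, ketone and alkene are inert to the chain.

**Step 14**
Reactants: 21 geranyl bromide; 22 1-(trimethylsilyl)propyne
Product: 23 [(5E)-6,10-dimethylundeca-5,9-dien-1-yn-1-yl]trimethylsilane
Conditions: 22, nBuLi, THF, −20 °C; then 21, −78 °C → rt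
Reagents that add atoms: none
Why: SN2 alkylation of a propargylic organolithium, in which the silyl cap forces deprotonation at the methyl group and steers the ambident anion to react at its propargylic carbon, and the primary allylic bromide is displaced without allylic transposition or loss of the (E)-geometry.

**Step 15**
Reactants: 23 [(5E)-6,10-dimethylundeca-5,9-dien-1-yn-1-yl]trimethylsilane
Product: 24 (5E)-6,10-dimethylundeca-5,9-dien-1-yne
Conditions: K2CO3 (cat.), MeOH, rt
Reagents that add atoms: none
Why: Base-catalysed protiodesilylation of an alkynylsilane, in which methoxide attacks silicon, methanol protonates the departing acetylide, and the trisubstituted alkenes are inert.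

**Step 16**
Reactants: 24 (5E)-6,10-dimethylundeca-5,9-dien-1-yne
Product: 26 (1E,5E)-1-iodo-2,6,10-trimethylundeca-1,5,9-triene, via alkenyl dimethylalane 25 (not isolated)
Conditions: Me3Al, Cp2ZrCl2 (0.25 equiv), CH2Cl2, 0 °C → rt; I2, THF, −30 °C
Reagents that add atoms: trimethylaluminium, C[Al](C)C; iodine, II
Why: Negishi zirconium-catalysed carboalumination followed by iodinolysis, in which methyl and aluminium add syn across the terminal alkyne with aluminium on the terminal carbon and iodine replaces aluminium with retention, fixing the (E)-geometry of the future C13=C14 alkene.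

**Step 17**
Reactants: 20 cis-fused 8α-hydroxy-4,4,8,10-tetramethyl-9β-vinyldecalin-3-one; 26 (1E,5E)-1-iodo-2,6,10-trimethylundeca-1,5,9-triene
Product: 28 IN0671, (4aS,5R,6R,8aS)-6-hydroxy-1,1,4a,6-tetramethyl-5-[(3E,7E)-4,8,12-trimethyltrideca-3,7,11-trien-1-yl]octahydronaphthalen-2(1H)-one, via C12 B-alkyl-9-BBN adduct 27 (not isolated)
Conditions: 9-BBN, THF, rt; then aq. Cs2CO3, 26, Pd(dppf)Cl2 (5 mol%), AsPh3, DMF, rt
Reagents that add atoms: none
Why: B-alkyl Suzuki–Miyaura coupling, in which 9-BBN places boron on the terminal carbon C12 of the monosubstituted alkene much faster than it reduces a ketone flanked by the quaternary C4, the aqueous base destroys excess borane before the polyene 26 is introduced, and oxidative addition, transmetallation and reductive elimination at palladium all retain the (E)-alkenyl geometry, so the C12–C13 bond completes the target without touching any stereocentre.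

**Compound list**
1 | propanal | CCC=O | starting material
2 | 4-methylpent-1-en-3-one | CC(C)C(=O)C=C | starting material
3 | 2,6-dimethyl-5-oxoheptanal | CC(C)C(=O)CCC(C)C=O | intermediate
4 | but-3-en-2-one (methyl vinyl ketone) | CC(=O)C=C | starting material
5 | 2,6-dimethyl-7-(pyrrolidin-1-yl)hept-6-en-3-one (not isolated) | CC(C)C(=O)CCC(C)=CN1CCCC1 | intermediate
6 | 2,6-dimethyl-5-oxo-2-(3-oxobutyl)heptanal (not isolated) | CC(C)C(=O)CCC(C)(C=O)CCC(C)=O | intermediate
7 | 4-methyl-4-(4-methyl-3-oxopentyl)cyclohex-2-en-1-one (racemic) | CC(C)C(=O)CCC1(C)C=CC(=O)CC1 | intermediate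
8 | 4-methyl-4-{2-[2-(propan-2-yl)-1,3-dioxolan-2-yl]ethyl}cyclohex-2-en-1-one (racemic) | CC(C)C1(CCC2(C)C=CC(=O)CC2)OCCO1 | intermediate
9 | trimethylsilyl dienol ether of 8 (not isolated) | CC(C)C1(CCC2(C)C=CC(O[Si](C)(C)C)=CC2)OCCO1 | intermediate
10 | 4-methyl-4-{2-[2-(propan-2-yl)-1,3-dioxolan-2-yl]ethyl}cyclohexa-2,5-dien-1-one | CC(C)C1(CCC2(C)C=CC(=O)C=C2)OCCO1 | intermediate
11 | (4S,5R)-5-ethenyl-4-methyl-4-{2-[2-(propan-2-yl)-1,3-dioxolan-2-yl]ethyl}cyclohex-2-en-1-one | C=C[C@@H]1[C@@](C)(CCC2(C(C)C)OCCO2)C=CC(=O)C1 | intermediate
12 | (4S,5S,6S)-5-ethenyl-4,6-dimethyl-4-{2-[2-(propan-2-yl)-1,3-dioxolan-2-yl]ethyl}cyclohex-2-en-1-one | C=C[C@@H]1[C@@](C)(CCC2(C(C)C)OCCO2)C=CC(=O)[C@H]1C | intermediate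
13 | triethylsilyl dienol ether of 12 (C7=C8, not isolated) | C=C[C@@H]1[C@@](C)(CCC2(C(C)C)OCCO2)C=CC(O[Si](CC)(CC)CC)=C1C | intermediate
14 | (4S,5R,6S)-5-ethenyl-4,6-dimethyl-4-{2-[2-(propan-2-yl)-1,3-dioxolan-2-yl]ethyl}-6-(triethylsilyloxy)cyclohex-2-en-1-one | C=C[C@@H]1[C@@](C)(CCC2(C(C)C)OCCO2)C=CC(=O)[C@@]1(C)O[Si](CC)(CC)CC | intermediate
15 | (4S,5R,6S)-5-ethenyl-4,6-dimethyl-4-(4-methyl-3-oxopentyl)-6-(triethylsilyloxy)cyclohex-2-en-1-one (key-step precursor) | C=C[C@@H]1[C@@](C)(CCC(=O)C(C)C)C=CC(=O)[C@@]1(C)O[Si](CC)(CC)CC | intermediate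
16 | cis-fused (5S,8S,9R,10S)-4,4,8,10-tetramethyl-8α-(triethylsilyloxy)-9β-vinyldecalin-3,7-dione (key-step product) | C=C[C@@H]1[C@@]2(C)CCC(=O)C(C)(C)[C@H]2CC(=O)[C@@]1(C)O[Si](CC)(CC)CC | intermediate
17 | cis-fused (5S,8S,9R,10S)-8α-hydroxy-4,4,8,10-tetramethyl-9β-vinyldecalin-3,7-dione | C=C[C@@H]1[C@@]2(C)CCC(=O)C(C)(C)[C@H]2CC(=O)[C@@]1(C)O | intermediate
18 | cis-fused (5S,7S,8S,9R,10S)-7β,8α-dihydroxy-4,4,8,10-tetramethyl-9β-vinyldecalin-3-one | C=C[C@@H]1[C@@]2(C)CCC(=O)C(C)(C)[C@H]2C[C@H](O)[C@@]1(C)O | intermediate
19 | 7β-O-(phenoxythiocarbonyl) derivative of 18 | C=C[C@@H]1[C@@]2(C)CCC(=O)C(C)(C)[C@H]2C[C@H](OC(=S)Oc3ccccc3)[C@@]1(C)O | intermediate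
20 | cis-fused (5S,8R,9R,10S)-8α-hydroxy-4,4,8,10-tetramethyl-9β-vinyldecalin-3-one | C=C[C@@H]1[C@@]2(C)CCC(=O)C(C)(C)[C@H]2CC[C@@]1(C)O | intermediate
21 | geranyl bromide | CC(C)=CCC/C(C)=C/CBr | starting material
22 | 1-(trimethylsilyl)propyne | CC#C[Si](C)(C)C | starting material
23 | [(5E)-6,10-dimethylundeca-5,9-dien-1-yn-1-yl]trimethylsilane | CC(C)=CCC/C(C)=C/CCC#C[Si](C)(C)C | intermediate
24 | (5E)-6,10-dimethylundeca-5,9-dien-1-yne | CC(C)=CCC/C(C)=C/CCC#C | intermediate
25 | dimethyl[(1E,5E)-2,6,10-trimethylundeca-1,5,9-trien-1-yl]aluminium (not isolated) | CC(C)=CCC/C(C)=C/CC/C(C)=C/[Al](C)C | intermediate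
26 | (1E,5E)-1-iodo-2,6,10-trimethylundeca-1,5,9-triene | CC(C)=CCC/C(C)=C/CC/C(C)=C/I | intermediate
27 | C12 B-alkyl-9-borabicyclo[3.3.1]nonane adduct of 20 (not isolated) | C1CC2CCCC(C1)B2CC[C@@H]3[C@@]4(C)CCC(=O)C(C)(C)[C@H]4CC[C@@]3(C)O | intermediate
28 | IN0671, (4aS,5R,6R,8aS)-6-hydroxy-1,1,4a,6-tetramethyl-5-[(3E,7E)-4,8,12-trimethyltrideca-3,7,11-trien-1-yl]octahydronaphthalen-2(1H)-one | CC(C)=CCC/C(C)=C/CC/C(C)=C/CC[C@@H]1[C@@]2(C)CCC(=O)C(C)(C)[C@H]2CC[C@@]1(C)O | target

**Step count**
Total steps: 17. Longest linear sequence: 14 (steps 1–13, then 17). Steps 14–16 prepare the side-chain iodide in parallel.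

**Steps most likely to fail**

1. Step 9 (key step).
   - Risk: the crowded C4–C5 bond, flanked by two quaternary carbons, may not be held under equilibrating base, so retro-Michael opening could keep the open form dominant. The C2 enolate of the product could also close transannularly onto the C7 carbonyl in a reversible aldol.
   - Fallback: the same bond is made under kinetic, Lewis-acidic control, setting out from 15 and returning at 16.
   - Me3SiOTf and Et3N in CH2Cl2 under equilibrating conditions act on the only enolisable ketone. They should give the tetrasubstituted trimethylsilyl enol ether of 15, F1.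
   - Catalytic HNTf2 in CH2Cl2 at −78 °C then triggers an intramolecular Mukaiyama–Michael addition with silyl transfer. This gives the C7 trimethylsilyl enol ether of 16, F2. No free enolate or C7 carbonyl is present there, so neither reversal nor aldol closure is open.
   - Brief treatment with aqueous citric acid in THF gives 16.

2. Step 5.
   - Risk: discrimination between the two ring faces next to C10 (methyl against the CH2 of the chain) may be poor. Vinyl transfer from aluminium may be sluggish or accompanied by methyl transfer, and enantioselectivity may erode.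
   - Fallback: both the nucleophile class and the bond-forming mechanism are changed, setting out from 10 and returning at 11 with no new intermediate.
   - A Hayashi–Miyaura addition is used: potassium vinyltrifluoroborate, [Rh(C2H4)2Cl]2 and (R)-BINAP in toluene/H2O. A vinyl–rhodium species inserts the enone, and the rhodium enolate is protonated in the protic medium.
   - The tight chiral pocket at rhodium is more sensitive to the substituent lying under the attacked face. Step 6 follows unchanged.

3. Step 12 (with step 13).
   - Risk: the neighbouring tertiary hydroxyl may close onto the thiocarbonyl group. Radical fragmentation of such a cyclic derivative would break the tertiary C8–O bond instead of the secondary C7–O bond.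
   - Fallback: a polar deoxygenation sets out from 18 and returns at 20.
   - MsCl in pyridine gives the 7β-methanesulfonate F3.
   - K2CO3 in MeOH closes the 7α,8α-epoxide F4 by intramolecular SN2 displacement with inversion at C7. This occurs from the diaxial conformer that the flexible cis-decalin can reach, and the C8–O bond and its configuration are untouched.
   - LiEt3BH in THF opens the epoxide at the less substituted C7 in a trans-diaxial sense and also reduces C3, giving the 3,8-diol F5 (C3 epimers, of no consequence).
   - DMP in CH2Cl2 oxidises the only secondary alcohol to give 20.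

**Further compounds**
F1 | step 9 | (4S,5R,6S)-5-ethenyl-4,6-dimethyl-4-[4-methyl-3-(trimethylsilyloxy)pent-3-en-1-yl]-6-(triethylsilyloxy)cyclohex-2-en-1-one | C=C[C@@H]1[C@@](C)(CCC(O[Si](C)(C)C)=C(C)C)C=CC(=O)[C@@]1(C)O[Si](CC)(CC)CC
F2 | step 9 | C7 trimethylsilyl enol ether (C6=C7) of 16 | C=C[C@@H]1[C@@]2(C)CCC(=O)C(C)(C)[C@H]2C=C(O[Si](C)(C)C)[C@@]1(C)O[Si](CC)(CC)CC
F0 | step 5 | none | none
F3 | step 12 | 7β-methanesulfonate of 18 | C=C[C@@H]1[C@@]2(C)CCC(=O)C(C)(C)[C@H]2C[C@H](OS(C)(=O)=O)[C@@]1(C)O
F4 | step 12 | cis-fused 7α,8α-epoxy-4,4,8,10-tetramethyl-9β-vinyldecalin-3-one | C=C[C@@H]1[C@@]2(C)CCC(=O)C(C)(C)[C@H]2C[C@H]3O[C@@]13C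
F5 | step 12 | cis-fused 4,4,8,10-tetramethyl-9β-vinyldecalin-3,8α-diol (C3 epimers) | C=C[C@@H]1[C@@]2(C)CCC(O)C(C)(C)[C@H]2CC[C@@]1(C)O
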